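The flasks differed in one amount: c(substrate) went from 0.30 M in midnight to 3.0 M in dusk, while the gas stayed held at 39 mM.

common to all: gas 39 mM (held)
- red: substrate 1.2 M; run made earlier
- summer: substrate 1.1 M; time 1.5 h
- midnight: substrate 0.30 M; time 1.5 h
- winter: substrate 1.5 M; time 1.5 h
- dusk: substrate 3.0 M; time 1.5 h
- spring: substrate 0.80 M; time 1.5 h
- noon: substrate 2.0 M; time 1.5 h

- red (time / min: ring / %): 3.00: 0; 8.00: 1.7; 15.0: 4.8; 25.0: 9.8; 30.0: 12.9

(scatter of a reading: 1 percentage point)

- a species is counted by the substrate in it: one open dimer or side product counts as two
- at the start none of activator is dissolved
- steps that have been proposed: substrate + activated form -> open dimer; gas <-> activator; substrate + ring -> side product; substrate + activator -> activated form; activated form -> ring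

- the flasks put in order of amount of ring, in percent of the substrate charged, best first, at 1.5 h (summer / midnight / winter / dusk / spring / noon)
- the amount of ring, in percent of the substrate charged of the flask you put first, at 1.5 h
- the amount of ring, in percent of the substrate charged of the flask you put last, at 1.5 h

I compared two amounts. The first was the charge. The second came from the red run, a 1.2 M charge whose ring rose from 4.8% at 15.0 min to 12.9% at 30.0 min. That is 6.48 mM/min of ring, a reading that carries the scatter of 1 percentage point. I assumed that this pace in molar held in the other flasks, with the same gas. Over 1.5 h it gives 0.583 M, which I called the ring budget. Set against the charge, the budget is 19.4% of the dusk charge, so I put dusk near that figure. In midnight the budget is more than the charge, so I expected that flask to be bounded by its charge instead.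

The forecast gave midnight > spring > summer > winter > noon > dusk, with 45% (28% to 72%) for midnight and 17% (7% to 29%) for dusk, on the ground that “selectivity falls as substrate rises”. My reckoning gave the same order and came near its dusk by another road, but for midnight it differed, since my bound was the charge itself.

The flasks came in the order midnight > spring > summer > winter > noon > dusk, with midnight at 83.4% and dusk at 24.5%.

    substrate + activated form → open dimer (k = 1.90 × 10⁻⁵ /M/s)
    gas ⇌ activator, rate k2*(csat - [activator]) (kL = 0.00900 /s)
    substrate + ring → side product (k = 1.20 × 10⁻⁴ /M/s)
    substrate + activator → activated form (k = 0.0250 /M/s)
    activated form → ring (k = 5.70 × 10⁻⁴ /s)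

Dusk held 0.735 M of ring against the budget of 0.583 M, and a neighbour flask, the dusk recipe read at 50 min, held 0.348 M against 0.324 M at the red pace for that time. In dusk at 0.719 h, activator was made 1.00 times as fast as it was used up, a quasi-steady state, and at 0.750 h c(activator), lower than the held 39 mM, stood at 0.00580 M.

The readings are calculated for an exercise; noise was put on by code.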